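(The numbers in the tables come from a simulation for substances that don't exist; scatter was added.)

I had no rate constants, so I looked for one number that the two earlier runs could give at the asked time.

the same everywhere: substrate 0.14 M

| charge | first nucleophile | second nucleophile | temperature | remark | time |
|---|---|---|---|---|---|
| dusk | 0.16 M | 0.21 M | 2 °C | run made earlier |  |
| spring | 0.25 M | 0.21 M | 19 °C | run made earlier |  |
| north-west | 0.112 M | 0.210 M | 25 °C |  | 4.0 min |
| north-east | 0.112 M | 0.210 M | −5 °C |  | 4.0 min |

- dusk (time / min: target / %): 0.833: 1.7; 2.00: 3.7; 4.00: 5.3; 6.00: 6.4; 10.0: 8.5; 12.0: 8.5; 15.0: 9.0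
- spring (time / min: target / %): 0.667: 8.3; 1.33: 11.3; 2.00: 13.6; 3.00: 14.9; 4.00: 16.6; 5.00: 17.7

(each reading ± 0.3 percentage points)

- percent here means substrate units held: one side product counts as two
- candidate steps: substrate <-> intermediate; first nucleophile + intermediate -> target; second nucleophile + intermediate -> other capture product; substrate <-> dormant form; 2 second nucleophile -> self-condensation product; substrate + target -> side product

- the best flask by amount of target, in percent of the substrate charged; "all alike" if 1.5 percentage points covers them all (north-west / north-east / all alike)
- amount of target at the end, in percent of the substrate charged, north-west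
- amount of target at the end, in percent of the substrate charged, north-east

1. Both runs were read at 4.00 min, the asked time. Dusk then held 5.3% target and spring 16.6%.

2. Each target carries one first nucleophile, so I divided by the equivalents charged. Dusk's 4.64% and spring's 9.30% are each a take-up: the fraction of the charged first nucleophile standing as target at that time.

3. Neither passed 9.30%, so I froze the first nucleophile at its charge, the usual pseudo-first-order move. Target then equals take-up times equivalents.

4. Take-up rose by a factor of 2.00 between dusk at 2 °C and spring at 19 °C, runs that also differ in first nucleophile. I read that factor as temperature and assumed the same factor per degree beyond that range.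

5. Both new flasks hold 0.800 equivalents. So I reckoned 9.51% for north-west and 2.79% for north-east. That gap of 6.7 percentage points is more than the margin of 1.5 points, so I chose north-west.

The forecast also chose north-west, with 11.5% and 2.1%, a north-west figure above mine, holding that “higher temperature favours the target”.

The flasks gave 13.7% in north-west and 2.29% in north-east, so north-west was best.

    substrate ⇌ intermediate (K = 0.00645, k = 0.0116 s⁻¹, Ea = 82.0 kJ mol⁻¹, ΔH = −9.00 kJ mol⁻¹)
    first nucleophile + intermediate → target (k = 13.2 L mol⁻¹ s⁻¹, Ea = 42.0 kJ mol⁻¹)
    second nucleophile + intermediate → other capture product (k = 7.61 L mol⁻¹ s⁻¹, Ea = 38.0 kJ mol⁻¹)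
    substrate ⇌ dormant form (K = 1.93, k = 0.0216 s⁻¹, Ea = 70.0 kJ mol⁻¹, ΔH = −14.0 kJ mol⁻¹)
    2 second nucleophile → self-condensation product (k = 0.0738 L mol⁻¹ s⁻¹, Ea = 48.0 kJ mol⁻¹)
    substrate + target → side product (k = 0.160 L mol⁻¹ s⁻¹, Ea = 50.0 kJ mol⁻¹)
    (constants at 25 °C)

North-east lay 0.5 points below my figure, with 96.4% of its first nucleophile left, so the freeze was fair there. North-west lay 4.2 points above it, with 67.5% left. Part of what holds north-west's target down is two steps acting together, the conversion of substrate + target into side product and the return of intermediate to substrate. Taken away singly, they lift that flask from 13.7% to 28.2% and 24.1%. For a flask like north-east kept at 10 °C, take-up gave 5.15%, and that flask held 7.94%.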